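Compound numbers used below follow the order of the steps. Atom numbering is that of the target: carbocycle C1–C14, C15 on C1 carrying methylene C17 and lactone carbonyl C16, methyls C18 (on C4), C19 (on C8) and C20 (on C12).

## The problem

Querciformolide C is a fourteen-membered carbocycle (C1–C14) that carries two further rings: an oxolane whose oxygen joins C4 and C7, and a seven-membered α-methylene lactone that runs from C1 through C15 and the carbonyl C16 to the oxygen on C12. Its seven stereocentres (1R,3S,4R,7S,8R,11R,12R) fall into three islands, C1, C3/C4/C7/C8 and C11/C12, separated by CH2 or CH2CH2 links, so no island can be relied on to control another and each needs its own source of chirality. Inside an island control is possible: C4 can come from the chiral pool, C7 and C8 from one face-selective epoxidation followed by an invertive ring closure, C3 from addition to an aldehyde next to C4, and C12 from addition to a ketone next to C11. Three centres (C4, C8, C12) are fully substituted and oxygen-bearing, and C12 is a tertiary carbinol that must end up acylated, which speaks against any late macrolactonisation onto it. The exo-methylene lactone is a Michael acceptor, its tertiary alkyl C–O bond ionises under strong acid, the secondary acetates at C3 and C11 would migrate or hydrolyse under base, and the C8 hydroxyl must stay free, so the methylene group and the acetates have to be installed last and under mild conditions. The feature that opens the route is the ester link C16–O–C12: in an open chain it already holds C13 (on C12) and C14 (on C1) within reach of each other, and C9/C10 is a second plain two-carbon bridge between the carbinol carbons C8 and C11, so both C13–C14 and C9–C10 can be made as alkenes from four vinyl groups.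

## Retrosynthesis

**Acetates and silyl ethers (35 from 34 from 33).** The two acetate C–O bonds are cut first. Target 35 comes from triol 34, whose secondary hydroxyls at C3 and C11 should acylate while the tertiary C8 hydroxyl does not, and 34 comes from the bis(silyl ether) 33. Cutting here and not earlier keeps base-labile acetates out of every enolate and organometallic step. The forward reaction must acetylate without conjugate addition to the methylene lactone.

**Exocyclic methylene (33 from 30).** The C15=C17 bond is cut, giving the saturated lactone 30, which has a single enolisable position. Carrying the methylene through the ring closure as an acrylate-type ester was rejected, because that alkene would close onto the C12 vinyl group to a five-membered butenolide. The forward step needs a lactone enolate beside a free tertiary alcohol and two silyl ethers.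

**Saturation (30 from 29).** C13–C14 and C9–C10 are redrawn as alkenes, which gives the bicyclic diene 29 without touching a stereocentre. The forward reaction must reduce two disubstituted alkenes without hydrogenolysis of the allylic C–O bonds.

**Key disconnection (29 from 27 from 26).** Both ring alkenes are cut, which opens the lactone and the carbocycle at once and leads to the acyclic tetra-vinyl ester 27.
- The neighbouring cuts are worse: the lactone C–O bond would need macrolactonisation onto the tertiary C12 hydroxyl, and a carbocycle C–C bond would have to be formed together with a new stereocentre. Here two rings close and no stereocentre is made, so all seven centres can be fixed beforehand in open-chain fragments.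
- Ester 27 carries a free C8 hydroxyl and is made from its triethylsilyl ether 26. A vinyl group on a fully substituted carbon bearing a bulky silyl ether is a poor metathesis partner, whereas tertiary allylic alcohols are good ones.
- The forward reaction needs pairing selectivity among four vinyl groups and a macrocyclisation at high dilution.

**Ester (26 from 15 and 24).** The C16–O bond is cut into acid 15 (C1, C3, C4, C7, C8) and alcohol 24 (C11, C12). This is the most convergent cut, and it is intermolecular. It asks for acylation of a hindered tertiary alcohol, which is done through the acid chloride 25 and the alkoxide of 24.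

**C1 centre (15 from 14 from 13 from 11 and 12).** The C1–C15 bond is cut. The branched malonate 13 comes from the linear allylic carbonate 11 and dimethyl malonate 12 by iridium-catalysed allylic alkylation. This sets C1 and installs both its vinyl group and the two-carbon acid arm in one step; an auxiliary-based conjugate addition or a Claisen route would take longer. Carbonate 11 comes from diene 10 by cross-metathesis at its only unhindered alkene. The forward reaction needs catalyst control that ignores the remote C3 centre.

**C8 vinyl group and C3 carbinol (10 from 9 from 8 from 7 from 6).** The C9 methylene is cut back to aldehyde 9, which has no α-hydrogen and comes directly from the primary silyl ether 8. The C2–C3 bond is cut by an allylboration transform, homoallylic alcohol 7 from aldehyde 6. The order is dictated by chemoselectivity: the vinyl group inherited from linalool must be cleaved to the C3 aldehyde before any other vinyl group exists.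

**Oxolane (6 from 5 from 4 from 3 from 2 from 1).** The C7–O bond is cut to the epoxy alcohol 3, which comes from allylic alcohol 2 and this from (R)-linalool 1 by allylic oxidation. Linalool supplies C4 with its methyl, oxygen and a vinyl group (the future C3), plus C5–C9 and C19. The forward reactions need a reagent-controlled epoxidation (C7, C8) and a 5-exo epoxide opening with inversion at C7.

**Alcohol fragment (24 from 23 from 22 from 21 from 20 from 19 from 18 from 17 from 16).** The C12–C13 bond is cut by a chelate-controlled vinyl addition to methyl ketone 18, made from the glycerate ester 16 through amide 17. The C10 methylene is cut back to aldehyde 23. Compounds 20–22 are the protecting-group changes that leave the tertiary hydroxyl free and the C11 oxygen silylated.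

## Roads not taken

**Alternative 1: furan (4+3) cycloaddition.**
- Cut: C7–C8 and C3–C4, giving the oxygen-bridged bicyclic keto aldehyde A1.
- Forward step: 2-methylfuran A2 and the iminium ion of the silyloxydienal A3 (formed with a chiral imidazolidinone salt) would combine stepwise to the seven-membered carbocycle and with it the bridged five-membered ether.
- Merits: one catalytic enantioselective step from achiral, very cheap materials sets the C4 quaternary ether centre and the cis relation across the bridging oxygen. In this respect it is better than the chosen plan, which depends on the optical purity of a terpene and a stoichiometric chiral pool.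
- Weak points: A1 is only a C2–C10 fragment. Its carbocycle contains a C2–C8 bond that the target lacks; this bond has to be cut again and C2 brought from the ketone level down to a methylene bonded to C1. C8 arrives as a CH and still needs both its methyl and its hydroxyl, C3 needs an oxygen, the C5=C6 alkene must be reduced, and the unsymmetrical furan raises a regiochemical question. The fourteen-membered ring and the lactone remain unsolved.
- Comparison: the chosen plan reaches the same segment (compound 4) in two steps with C4, C7 and C8 correct and then closes both large rings in one step. What it sets against the catalytic elegance of A1 is step economy after the key step.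

**Alternative 2: transannular Rauhut–Currier closure.**
- Cut: C1–C15.
- Forward step: a nucleophilic phosphine would add to the acrylate of the macrocyclic enone A5, the resulting enolate carbon C15 would attack C1, and loss of the phosphine would give the methylene lactone A4.
- Merits: the lactone ring, the C1 centre and the exocyclic methylene appear together, so no separate methylenation is needed, and the tertiary C12 hydroxyl only has to be acylated by a small acrylate. Both points are better than in the chosen plan, which needs a demanding esterification (step 20) and a separate methylenation (step 24).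
- Weak points: A5 presupposes a fourteen-membered carbocycle made by some other ring closure. C1 would be set transannularly by the conformation of a flexible macrocycle with no reagent control. Rauhut–Currier closures to seven-membered rings are rare, and the phosphine can also add to the enone. The C3 ketone of A4 must later be reduced to the 3S alcohol beside quaternary C4.
- Comparison: the chosen plan sets C1 and C3 in open-chain intermediates by catalyst and reagent control and forms no stereocentre during ring closure.

**Alternative 3: cathodic decarboxylative radical macrocyclisation.**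
- Cut: C8–C9.
- Forward step: cathodic reduction of the redox-active ester A7 would release a tertiary α-silyloxy radical at C8 that adds to the terminal carbon of the C11 vinyl ketone, giving macrocycle A6.
- Merits: the ring closes through an sp3–sp3 bond at the final oxidation level of C9/C10, the radical and acceptor are polarity-matched, and no bulky alkene pair has to meet. It avoids the hydrogenation step and the steric problem at C8/C11 that the chosen plan has to manage.
- Weak points: the C8 stereocentre is erased in the radical and re-formed during macrocyclisation under uncertain substrate control. The C11 ketone then needs a diastereoselective reduction next to the acyloxy-bearing C12, where acyl migration threatens. The vinyl ketone on a fully substituted carbon is prone to polymerisation and premature reduction at the electrode.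
- Comparison: the chosen plan fixes C8 early by epoxidation and C11 in the small fragment 24, and keeps every centre intact through the ring closure.

Key step: step 22

Remark (assumption): in step 10 the (Ra,R,R)-phosphoramidite is taken to deliver the malonate to the face of C1 that gives (1S)-13, as it does for simple (E)-allyl carbonates; the enantiomeric ligand is equally available should the sense be opposite.

Remark: the C9=C10 alkene of 29 is drawn E; either geometry serves, because it is hydrogenated in step 23.

## Route

Step 1
Reactants: 1 (R)-(−)-linalool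
Product: 2 (2E,6R)-2,6-dimethylocta-2,7-diene-1,6-diol
Conditions: SeO2 (cat.), tBuOOH, salicylic acid (cat.), CH2Cl2, rt
Reagents that add atoms: tert-butyl hydroperoxide, CC(C)(C)OO (terminal oxygen source; the oxygen is relayed by SeO2, O=[Se]=O)
Why: Selenium dioxide allylic oxidation (ene reaction, then [2,3]-sigmatropic shift) attacks the electron-rich trisubstituted alkene and gives the (E)-allylic alcohol; the vinyl group of the tertiary carbinol is too electron-poor to react, so C4 is untouched.

Step 2
Reactants: 2 (2E,6R)-2,6-dimethylocta-2,7-diene-1,6-diol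
Product: 4 (2R)-2-[(2S,5R)-5-ethenyl-5-methyloxolan-2-yl]propane-1,2-diol (4R,7S,8R), via epoxy diol 3 (not isolated)
Conditions: Ti(OiPr)4 (10 mol%), D-(−)-diethyl tartrate (12 mol%), tBuOOH, 4 Å molecular sieves, CH2Cl2, −20 °C; then camphorsulfonic acid (cat.), CH2Cl2, 0 °C to rt
Reagents that add atoms: tert-butyl hydroperoxide, CC(C)(C)OO
Why: Sharpless asymmetric epoxidation of the (E)-2-methyl allylic alcohol with the D-tartrate should give the (7R,8R)-epoxide under reagent control, the tertiary vinyl carbinol being a very slow substrate. Acid then triggers 5-exo opening by the C4 hydroxyl at C7 with inversion (7S), and the epoxide oxygen stays on C8 (8R).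

Step 3
Reactants: 4 oxolane diol
Product: 5 bis(triethylsilyl) ether of 4 (C8 and C9 oxygens silylated; 4R,7S,8R)
Conditions: Et3SiOTf, 2,6-lutidine, CH2Cl2, −78 to 0 °C
Reagents that add atoms: triethylsilyl trifluoromethanesulfonate, CC[Si](CC)(CC)OS(=O)(=O)C(F)(F)F
Why: Silyl triflates silylate primary and tertiary hydroxyls alike; the primary triethylsilyl ether is the later handle for C9 and the tertiary one protects C8 until step 21.

Step 4
Reactants: 5 bis(triethylsilyl) ether
Product: 6 (2R,5S)-5-[(2R)-1,2-bis(triethylsilyloxy)propan-2-yl]-2-methyloxolane-2-carbaldehyde (C3 aldehyde; 4R,7S,8R)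
Conditions: O3, CH2Cl2, −78 °C; then PPh3, −78 °C to rt
Reagents that add atoms: ozone, [O-][O+]=O
Why: Ozonolysis with reductive work-up cleaves the only alkene; the aldehyde has no α-hydrogen, so C4 cannot epimerise.

Step 5
Reactants: 6 C3 aldehyde
Product: 7 (1S)-1-[(2R,5S)-5-[(2R)-1,2-bis(triethylsilyloxy)propan-2-yl]-2-methyloxolan-2-yl]but-3-en-1-ol (3S,4R,7S,8R)
Conditions: (−)-Ipc2B(allyl), Et2O, −78 °C; then aq. NaOH, H2O2, 0 °C to rt
Reagents that add atoms: (−)-B-allyldiisopinocampheylborane, C=CCB([C@@H]1C[C@@H]2C[C@H]([C@H]1C)C2(C)C)[C@@H]1C[C@@H]2C[C@H]([C@H]1C)C2(C)C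
Why: Brown allylboration through a closed chair transition state; this enantiomer of the reagent adds to the Si face of aldehydes, which gives 3S here. Reagent control is expected to outweigh the weak bias of the α-alkoxy quaternary centre.

Step 6
Reactants: 7 homoallylic alcohol
Product: 8 tert-butyldimethylsilyl ether of 7 (C3 OTBS, C8 and C9 OTES; 3S,4R,7S,8R)
Conditions: tBuMe2SiOTf, 2,6-lutidine, CH2Cl2, −78 to 0 °C
Reagents that add atoms: tert-butyldimethylsilyl trifluoromethanesulfonate, CC(C)(C)[Si](C)(C)OS(=O)(=O)C(F)(F)F
Why: Silyl triflate silylation of a hindered secondary alcohol; the tert-butyldimethylsilyl group is chosen to outlast the triethylsilyl ethers.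

Step 7
Reactants: 8 tris(silyl) ether
Product: 9 (2S)-2-[(2S,5R)-5-[(1S)-1-(tert-butyldimethylsilyloxy)but-3-en-1-yl]-5-methyloxolan-2-yl]-2-(triethylsilyloxy)propanal (C9 aldehyde; 3S,4R,7S,8S, the C8 descriptor changing only because the formyl group outranks C7)
Conditions: (COCl)2, DMSO, CH2Cl2, −78 to −30 °C; then Et3N, −78 °C to rt
Reagents that add atoms: none
Why: Under Swern conditions the chlorosulfonium salt cleaves a primary triethylsilyl ether and oxidises it to the aldehyde in the same flask, while tertiary triethylsilyl and secondary tert-butyldimethylsilyl ethers are inert. The aldehyde has no α-hydrogen, so C8 is safe.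

Step 8
Reactants: 9 C9 aldehyde
Product: 10 diene with vinyl on C8 and terminal alkene at C1 (C3 OTBS, C8 OTES; 3S,4R,7S,8R)
Conditions: Ph3PCH3Br, KN(SiMe3)2, THF, 0 °C to rt
Reagents that add atoms: methyltriphenylphosphonium bromide (as its ylide), C[P+](c1ccccc1)(c1ccccc1)c1ccccc1.[Br-]
Why: Wittig methylenation of a non-enolisable aldehyde; the hindered carbonyl is the reason for running it above −78 °C.

Step 9
Reactants: 10 diene
Product: 11 (E)-allylic methyl carbonate (C1=CH–CH2OCO2Me; 3S,4R,7S,8R)
Conditions: allyl methyl carbonate (4 equiv), second-generation Grubbs catalyst (H2IMes)(PCy3)Cl2Ru=CHPh (5 mol%), CH2Cl2, 40 °C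
Reagents that add atoms: allyl methyl carbonate, C=CCOC(=O)OC
Why: Olefin cross-metathesis at the unhindered terminal alkene; the vinyl group on the fully substituted, silyloxy-bearing C8 should not load the catalyst, and the E-alkene is the thermodynamic product.

Step 10
Reactants: 11 (E)-allylic methyl carbonate; 12 dimethyl malonate
Product: 13 branched malonate, dimethyl 2-substituted malonate with vinyl on C1 (1S,3S,4R,7S,8R)
Conditions: [Ir(cod)Cl]2 (2 mol%), (Ra,R,R)-O,O'-(1,1'-binaphthalene-2,2'-diyl)-N,N-bis(1-phenylethyl)phosphoramidite (4 mol%), 1,5,7-triazabicyclo[4.4.0]dec-5-ene (8 mol%), THF, rt to 50 °C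
Reagents that add atoms: none
Why: Iridium-catalysed asymmetric allylic alkylation through a cyclometalated iridium phosphoramidite allyl complex gives the branched product with the malonate on C1. The ligand sets C1 under catalyst control, and the methoxide released from the carbonate serves as base.

Step 11
Reactants: 13 branched malonate
Product: 14 methyl ester (C16 ester, vinyl on C1; 1R,3S,4R,7S,8R)
Conditions: LiCl, H2O, DMSO, 140 °C
Reagents that add atoms: none
Why: Krapcho dealkoxycarbonylation (chloride demethylates one ester, the carboxylate loses carbon dioxide) under neutral conditions that silyl ethers tolerate; C1 is not α to a carbonyl afterwards and keeps its configuration.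

Step 12
Reactants: 14 methyl ester
Product: 15 C16 carboxylic acid (1R,3S,4R,7S,8R)
Conditions: LiOH, THF/MeOH/H2O, rt; then 0.5 M HCl to pH 4, 0 °C
Reagents that add atoms: lithium hydroxide, [Li+].[OH-]
Why: Saponification of an unhindered methyl ester; the hindered silyl ethers are stable to aqueous hydroxide at room temperature.

Step 13
Reactants: 16 methyl (R)-2,2-dimethyl-1,3-dioxolane-4-carboxylate
Product: 18 1-[(4R)-2,2-dimethyl-1,3-dioxolan-4-yl]ethan-1-one, via Weinreb amide 17 (not isolated)
Conditions: MeNH(OMe)·HCl, iPrMgCl, THF, −20 °C; then MeMgBr, −20 to 0 °C; aq. NH4Cl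
Reagents that add atoms: methylmagnesium bromide, C[Mg]Br (N,O-dimethylhydroxylamine hydrochloride, CNOC.Cl, adds atoms to intermediate 17 only)
Why: The magnesium amide converts the ester into the Weinreb amide, whose chelated tetrahedral adduct with the methyl Grignard reagent prevents over-addition; at low temperature the α-stereocentre (the future C11) is not enolised.

Step 14
Reactants: 18 methyl ketone
Product: 19 (2R)-2-[(4R)-2,2-dimethyl-1,3-dioxolan-4-yl]but-3-en-2-ol (11R,12R)
Conditions: MgBr2·OEt2, CH2Cl2, −78 °C; then vinylMgBr (THF solution), −78 °C; aq. NH4Cl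
Reagents that add atoms: vinylmagnesium bromide, C=C[Mg]Br
Why: Cram-chelate addition: magnesium bridges the ketone oxygen and the α-oxygen of the dioxolane, and the vinyl group adds from the face of the α-hydrogen, anti to C10, which gives 12R from the 11R centre.

Step 15
Reactants: 19 tertiary alcohol
Product: 20 (2R,3R)-3-methylpent-4-ene-1,2,3-triol (11R,12R)
Conditions: AcOH/H2O (4:1), rt
Reagents that add atoms: none
Why: Mild acetal hydrolysis; the tertiary allylic alcohol is flanked by an oxygen-bearing carbon and should not ionise under acetic acid.

Step 16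
Reactants: 20 triol
Product: 21 (3R,4R)-4,5-bis(tert-butyldimethylsilyloxy)-3-methylpent-1-en-3-ol
Conditions: tBuMe2SiCl (2.4 equiv), imidazole, 4-(dimethylamino)pyridine (cat.), DMF, rt to 40 °C
Reagents that add atoms: tert-butyldimethylsilyl chloride, CC(C)(C)[Si](C)(C)Cl
Why: Silyl chloride with imidazole silylates the primary and secondary hydroxyls and leaves the tertiary one free, as needed for step 20.

Step 17
Reactants: 21 bis(silyl) ether
Product: 22 (2R,3R)-2-(tert-butyldimethylsilyloxy)-3-methylpent-4-ene-1,3-diol
Conditions: HF·pyridine, pyridine, THF, 0 °C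
Reagents that add atoms: none
Why: Buffered fluoride cleaves the primary silyl ether much faster than the hindered secondary one, and the acidic medium does not promote silyl migration.

Step 18
Reactants: 22 diol
Product: 23 (2S,3R)-2-(tert-butyldimethylsilyloxy)-3-hydroxy-3-methylpent-4-enal (C10 aldehyde; 11S,12R, the C11 descriptor changing only because the formyl group outranks C12)
Conditions: Dess–Martin periodinane, pyridine, CH2Cl2, 0 °C
Reagents that add atoms: none
Why: Dess–Martin oxidation of the primary alcohol under buffered, non-basic conditions; the tertiary alcohol cannot be oxidised and the α-silyloxy centre is not epimerised.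

Step 19
Reactants: 23 C10 aldehyde
Product: 24 (3R,4R)-4-(tert-butyldimethylsilyloxy)-3-methylhexa-1,5-dien-3-ol (11R,12R)
Conditions: Ph3PCH3Br, KN(SiMe3)2 (3 equiv of ylide), THF, −78 °C (aldehyde added to the ylide), then to 0 °C
Reagents that add atoms: methyltriphenylphosphonium bromide (as its ylide), C[P+](c1ccccc1)(c1ccccc1)c1ccccc1.[Br-]
Why: Wittig methylenation; adding the aldehyde to excess salt-free ylide at low temperature should make olefination faster than retro-aldol cleavage or α-epimerisation of the alkoxide.

Step 20
Reactants: 15 C16 carboxylic acid; 24 diene alcohol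
Product: 26 tetra-vinyl ester with C8 OTES (ester of the C12 oxygen with C16; C3 and C11 OTBS; 1R,3S,4R,7S,8R,11R,12R), via acid chloride 25 (not isolated)
Conditions: 15, 1-chloro-N,N,2-trimethylprop-1-en-1-amine, CH2Cl2, 0 °C; separately 24, LiN(SiMe3)2, THF, −78 °C; then 25 added, −78 to −40 °C
Reagents that add atoms: 1-chloro-N,N,2-trimethylprop-1-en-1-amine, CC(C)=C(Cl)N(C)C (supplies the chlorine of intermediate 25 only)
Why: Acylation of a preformed tertiary lithium alkoxide with an acid chloride made under neutral conditions, the standard way to esters of tertiary allylic alcohols. The low temperature is meant to keep the C11 silyl group from migrating to the alkoxide, and C1 is β to the carbonyl, so even passage through the ketene leaves it intact.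

Step 21
Reactants: 26 tetra-vinyl ester with C8 OTES
Product: 27 tetra-vinyl ester with free C8 hydroxyl (C3 and C11 OTBS; 1R,3S,4R,7S,8R,11R,12R)
Conditions: HF·pyridine, pyridine, THF, 0 °C
Reagents that add atoms: none
Why: Selective desilylation: the triethylsilyl ether is far more labile than the two secondary tert-butyldimethylsilyl ethers, each of which sits beside a fully substituted carbon. The free tertiary allylic alcohol makes the C9 vinyl group a better metathesis partner.

Step 22
Reactants: 27 tetra-vinyl ester with free C8 hydroxyl
Product: 29 bicyclic diene, Z-unsaturated seven-membered lactone and fourteen-membered carbocycle (C3 and C11 OTBS, C8 OH; 1R,3S,4R,7S,8R,11R,12R), via monocyclic lactone 28 (not isolated)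
Conditions: second-generation Grubbs catalyst (H2IMes)(PCy3)Cl2Ru=CHPh (5 + 5 mol%), 1,4-benzoquinone (10 mol%), toluene (1 mM), 40 °C then 80 °C, argon sparge
Reagents that add atoms: none
Why: Olefin metathesis through ruthenium alkylidenes and ruthenacyclobutanes, run as two ring closures in one flask; the closest known reaction types are ring-closing metathesis to seven-membered unsaturated lactones and macrocyclic ring-closing metathesis. The catalyst should load first on the C14 vinyl group at C1, the only one without an oxygen-bearing or fully substituted neighbour, and the ester tether then presents the C13 vinyl group for closure of the seven-membered lactone 28 (ring-closing of a 1,8-diene through the ester, Z-alkene by ring constraint, helped by the geminal substitution at C12). The remaining vinyl groups at C11 and C8 can only pair with each other: the alkylidene should form at C10 and close on the C9 vinyl group of the free tertiary allylic alcohol to give the fourteen-membered ring (macrocyclic mode, high dilution, ethylene swept out). No stereocentre is formed, and the C9=C10 geometry is irrelevant because both new alkenes are hydrogenated in step 23. The selectivity needed is pairing selectivity: C14 with C13 and C9 with C10, not C14 with C10 (eight-membered lactone), C13 with C9 (thirteen-membered ring) or C14 with C9 (nine-membered ring). It is secured by ring size, the seven-membered closure being much faster than the medium-ring and crossed alternatives, by the steric ranking of the four vinyl groups, and by the unprotected C8 oxygen, which keeps the most hindered alkene a competent acceptor. Benzoquinone is added to suppress alkene isomerisation by ruthenium hydrides.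

Step 23
Reactants: 29 bicyclic diene
Product: 30 saturated bicyclic lactone (C3 and C11 OTBS, C8 OH; 1R,3S,4R,7S,8R,11R,12R)
Conditions: H2 (1–4 atm), PtO2, EtOAc, rt
Reagents that add atoms: none
Why: Heterogeneous hydrogenation of two disubstituted alkenes; PtO2 in a neutral solvent is chosen over palladium catalysts to limit hydrogenolysis of the allylic lactone, silyl ether and alcohol C–O bonds.

Step 24
Reactants: 30 saturated bicyclic lactone
Product: 33 α-methylene lactone bis(tert-butyldimethylsilyl) ether (C8 OH; 1R,3S,4R,7S,8R,11R,12R), via Mannich base 31 (not isolated), via methiodide 32 (not isolated)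
Conditions: LiN(iPr)2 (2.3 equiv), THF, −78 °C; CH2=NMe2+ I−, −78 °C to rt; aqueous work-up; MeI, MeOH, rt; then DBU, CH2Cl2, rt
Reagents that add atoms: N,N-dimethylmethyleneiminium iodide (Eschenmoser's salt), C=[N+](C)C.[I-] (iodomethane, CI, adds a methyl group to intermediate 32 only)
Why: Mannich reaction of the lactone enolate with Eschenmoser's salt at C15, the only enolisable position (the second equivalent of base is consumed by the C8 hydroxyl), then quaternisation and base-induced elimination of trimethylamine; the new C15 centre of 31 is destroyed again and C1 is not acidic.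

Step 25
Reactants: 33 α-methylene lactone bis(silyl ether)
Product: 34 3,8,11-triol (1R,3S,4R,7S,8R,11R,12R)
Conditions: aq. HF (48%), MeCN, 0 °C to rt
Reagents that add atoms: none
Why: Acidic fluoride desilylation; it avoids the basic fluoride sources that would invite oxa-Michael addition to the methylene lactone or acyl migration from the C12 oxygen.

Step 26
Reactants: 34 triol
Product: 35 querciformolide C
Conditions: Ac2O, pyridine, 4-(dimethylamino)pyridine (cat.), CH2Cl2, 0 °C to rt
Reagents that add atoms: acetic anhydride, CC(=O)OC(C)=O
Why: Acetylation of the two secondary alcohols at C3 and C11; the tertiary C8 hydroxyl beside the oxolane is too hindered to react under these conditions.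

## Compound list

1 | (R)-(−)-linalool | C=C[C@@](O)(C)CCC=C(C)C | starting material
2 | (2E,6R)-2,6-dimethylocta-2,7-diene-1,6-diol | C=C[C@@](O)(C)CC/C=C(\C)CO | intermediate
3 | epoxy diol, (3R)-5-[(2R,3R)-3-(hydroxymethyl)-3-methyloxiran-2-yl]-3-methylpent-1-en-3-ol | C=C[C@@](O)(C)CC[C@H]1O[C@]1(C)CO | intermediate (not isolated)
4 | (2R)-2-[(2S,5R)-5-ethenyl-5-methyloxolan-2-yl]propane-1,2-diol | C=C[C@@]1(C)CC[C@H](O1)[C@](C)(O)CO | intermediate
5 | bis(triethylsilyl) ether of 4 | C=C[C@@]1(C)CC[C@H](O1)[C@](C)(O[Si](CC)(CC)CC)CO[Si](CC)(CC)CC | intermediate
6 | (2R,5S)-5-[(2R)-1,2-bis(triethylsilyloxy)propan-2-yl]-2-methyloxolane-2-carbaldehyde | O=C[C@@]1(C)CC[C@H](O1)[C@](C)(O[Si](CC)(CC)CC)CO[Si](CC)(CC)CC | intermediate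
7 | (1S)-1-[(2R,5S)-5-[(2R)-1,2-bis(triethylsilyloxy)propan-2-yl]-2-methyloxolan-2-yl]but-3-en-1-ol | C=CC[C@H](O)[C@@]1(C)CC[C@H](O1)[C@](C)(O[Si](CC)(CC)CC)CO[Si](CC)(CC)CC | intermediate
8 | tert-butyldimethylsilyl ether of 7 | C=CC[C@H](O[Si](C)(C)C(C)(C)C)[C@@]1(C)CC[C@H](O1)[C@](C)(O[Si](CC)(CC)CC)CO[Si](CC)(CC)CC | intermediate
9 | (2S)-2-[(2S,5R)-5-[(1S)-1-(tert-butyldimethylsilyloxy)but-3-en-1-yl]-5-methyloxolan-2-yl]-2-(triethylsilyloxy)propanal | C=CC[C@H](O[Si](C)(C)C(C)(C)C)[C@@]1(C)CC[C@H](O1)[C@](C)(O[Si](CC)(CC)CC)C=O | intermediate
10 | diene: C3 OTBS, C8 OTES, vinyl on C8, terminal alkene at C1 (3S,4R,7S,8R) | C=CC[C@H](O[Si](C)(C)C(C)(C)C)[C@@]1(C)CC[C@H](O1)[C@](C)(O[Si](CC)(CC)CC)C=C | intermediate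
11 | (E)-allylic methyl carbonate of the C1 alkene (3S,4R,7S,8R) | COC(=O)OC/C=C/C[C@H](O[Si](C)(C)C(C)(C)C)[C@@]1(C)CC[C@H](O1)[C@](C)(O[Si](CC)(CC)CC)C=C | intermediate
12 | dimethyl malonate | COC(=O)CC(=O)OC | starting material
13 | branched malonate with vinyl on C1 (1S,3S,4R,7S,8R) | COC(=O)C(C(=O)OC)[C@H](C=C)C[C@H](O[Si](C)(C)C(C)(C)C)[C@@]1(C)CC[C@H](O1)[C@](C)(O[Si](CC)(CC)CC)C=C | intermediate
14 | C16 methyl ester (1R,3S,4R,7S,8R) | COC(=O)C[C@H](C=C)C[C@H](O[Si](C)(C)C(C)(C)C)[C@@]1(C)CC[C@H](O1)[C@](C)(O[Si](CC)(CC)CC)C=C | intermediate
15 | C16 carboxylic acid (1R,3S,4R,7S,8R) | OC(=O)C[C@H](C=C)C[C@H](O[Si](C)(C)C(C)(C)C)[C@@]1(C)CC[C@H](O1)[C@](C)(O[Si](CC)(CC)CC)C=C | intermediate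
16 | methyl (R)-2,2-dimethyl-1,3-dioxolane-4-carboxylate | COC(=O)[C@H]1COC(C)(C)O1 | starting material
17 | (R)-N-methoxy-N,2,2-trimethyl-1,3-dioxolane-4-carboxamide | CON(C)C(=O)[C@H]1COC(C)(C)O1 | intermediate (not isolated)
18 | 1-[(4R)-2,2-dimethyl-1,3-dioxolan-4-yl]ethan-1-one | CC(=O)[C@H]1COC(C)(C)O1 | intermediate
19 | (2R)-2-[(4R)-2,2-dimethyl-1,3-dioxolan-4-yl]but-3-en-2-ol | C=C[C@@](C)(O)[C@H]1COC(C)(C)O1 | intermediate
20 | (2R,3R)-3-methylpent-4-ene-1,2,3-triol | C=C[C@@](C)(O)[C@H](O)CO | intermediate
21 | (3R,4R)-4,5-bis(tert-butyldimethylsilyloxy)-3-methylpent-1-en-3-ol | C=C[C@@](C)(O)[C@H](O[Si](C)(C)C(C)(C)C)CO[Si](C)(C)C(C)(C)C | intermediate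
22 | (2R,3R)-2-(tert-butyldimethylsilyloxy)-3-methylpent-4-ene-1,3-diol | C=C[C@@](C)(O)[C@H](O[Si](C)(C)C(C)(C)C)CO | intermediate
23 | (2S,3R)-2-(tert-butyldimethylsilyloxy)-3-hydroxy-3-methylpent-4-enal | C=C[C@@](C)(O)[C@H](O[Si](C)(C)C(C)(C)C)C=O | intermediate
24 | (3R,4R)-4-(tert-butyldimethylsilyloxy)-3-methylhexa-1,5-dien-3-ol | C=C[C@@](C)(O)[C@H](O[Si](C)(C)C(C)(C)C)C=C | intermediate
25 | acid chloride of 15 | ClC(=O)C[C@H](C=C)C[C@H](O[Si](C)(C)C(C)(C)C)[C@@]1(C)CC[C@H](O1)[C@](C)(O[Si](CC)(CC)CC)C=C | intermediate (not isolated)
26 | tetra-vinyl ester, C8 OTES, C3 and C11 OTBS | C=C[C@@](C)(OC(=O)C[C@H](C=C)C[C@H](O[Si](C)(C)C(C)(C)C)[C@@]1(C)CC[C@H](O1)[C@](C)(O[Si](CC)(CC)CC)C=C)[C@H](O[Si](C)(C)C(C)(C)C)C=C | intermediate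
27 | tetra-vinyl ester, C8 OH, C3 and C11 OTBS | C=C[C@@](C)(OC(=O)C[C@H](C=C)C[C@H](O[Si](C)(C)C(C)(C)C)[C@@]1(C)CC[C@H](O1)[C@](C)(O)C=C)[C@H](O[Si](C)(C)C(C)(C)C)C=C | intermediate
28 | monocyclic Z-unsaturated seven-membered lactone with vinyl groups on C8 and C11 | C1C(=O)O[C@](C)(/C=C\[C@@H]1C[C@H](O[Si](C)(C)C(C)(C)C)[C@@]2(C)CC[C@H](O2)[C@](C)(O)C=C)[C@H](O[Si](C)(C)C(C)(C)C)C=C | intermediate (not isolated)
29 | bicyclic diene, unsaturated lactone and fourteen-membered ring, C8 OH | C1C(=O)O[C@]2(C)/C=C\[C@@H]1C[C@H](O[Si](C)(C)C(C)(C)C)[C@@]1(C)CC[C@H](O1)[C@](C)(O)/C=C/[C@H]2O[Si](C)(C)C(C)(C)C | intermediate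
30 | saturated bicyclic lactone, C3 and C11 OTBS, C8 OH | C1C(=O)O[C@]2(C)CC[C@@H]1C[C@H](O[Si](C)(C)C(C)(C)C)[C@@]1(C)CC[C@H](O1)[C@](C)(O)CC[C@H]2O[Si](C)(C)C(C)(C)C | intermediate
31 | Mannich base, C15 dimethylaminomethyl lactone (C15 epimers) | CN(C)CC1C(=O)O[C@]2(C)CC[C@@H]1C[C@H](O[Si](C)(C)C(C)(C)C)[C@@]1(C)CC[C@H](O1)[C@](C)(O)CC[C@H]2O[Si](C)(C)C(C)(C)C | intermediate (not isolated)
32 | methiodide of 31 | C[N+](C)(C)CC1C(=O)O[C@]2(C)CC[C@@H]1C[C@H](O[Si](C)(C)C(C)(C)C)[C@@]1(C)CC[C@H](O1)[C@](C)(O)CC[C@H]2O[Si](C)(C)C(C)(C)C.[I-] | intermediate (not isolated)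
33 | α-methylene lactone, C3 and C11 OTBS, C8 OH | C=C1C(=O)O[C@]2(C)CC[C@@H]1C[C@H](O[Si](C)(C)C(C)(C)C)[C@@]1(C)CC[C@H](O1)[C@](C)(O)CC[C@H]2O[Si](C)(C)C(C)(C)C | intermediate
34 | 3,8,11-triol | C=C1C(=O)O[C@]2(C)CC[C@@H]1C[C@H](O)[C@@]1(C)CC[C@H](O1)[C@](C)(O)CC[C@H]2O | intermediate
35 | querciformolide C | C=C1C(=O)O[C@]2(C)CC[C@@H]1C[C@H](OC(C)=O)[C@@]1(C)CC[C@H](O1)[C@](C)(O)CC[C@H]2OC(C)=O | target

## Step count and risks

Total step count: 26. Longest linear sequence: 19 steps (steps 1–12 and 20–26); the alcohol branch (steps 13–19) joins at step 20.

**Step 22 (key step).** The second closure may fail to keep pace with intermolecular metathesis: loading at C10 and attack on the C9 vinyl group are both sterically slowed, so the monocyclic lactone may oligomerise through its C10 vinyl group. If the seven-membered closure is not clearly fastest, C14 may also pair with C10. Fallback, a relay ring-closing metathesis that delivers the alkylidene to C10 from an unhindered terminus: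
- Aldehyde 23 would be olefinated with the ylide of hex-5-enyltriphenylphosphonium bromide to (3R,4R,5Z)-4-(tert-butyldimethylsilyloxy)-3-methylundeca-1,5,10-trien-3-ol F1.
- F1 would be acylated with acid chloride 25 as in step 20 to the relay ester F2, and desilylated at C8 as in step 21 to the relay ester F3.
- With the same ruthenium catalyst, loading at the terminal alkene of the relay chain should expel cyclopentene and place the alkylidene on C10, from where the macrocycle closes. The route is rejoined at 29.

**Step 20.** The lithium alkoxide of 24 may pass its neighbouring silyl group from the C11 oxygen to the C12 oxygen, after which the more reactive secondary alkoxide would be acylated. Acylation of the hindered tertiary alkoxide may also be slower than enolisation of the acid chloride to a ketene that dimerises. Fallback, acylation of the neutral alcohol by nucleophilic catalysis (Yamaguchi esterification): acid 15 would be converted with 2,4,6-trichlorobenzoyl chloride and Et3N into the mixed anhydride F4, which with alcohol 24 and 4-(dimethylamino)pyridine in toluene at 60–80 °C should give 26 without any alkoxide being formed.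

**Step 14.** Facial selectivity may be poor or reversed if the dioxolane oxygen does not chelate magnesium and the addition follows the open Felkin–Anh course, which leads to the C12 epimer. Fallback, inverting the order in which the two carbon groups arrive: ester 16 would be taken to amide 17 (isolated this time) and treated with vinylMgBr to give 1-[(4R)-2,2-dimethyl-1,3-dioxolan-4-yl]prop-2-en-1-one F5. Addition of MeLi or MeMgBr/CeCl3 to F5 under the same non-chelating preference then gives 19.

**Step 5.** Facial selectivity may drop if the α-alkoxy quaternary centre opposes the borane (mismatched pairing), and the neopentyl-type aldehyde may add slowly. Fallback, oxidation and reagent-controlled reduction: the epimer mixture 7 would be oxidised with Dess–Martin periodinane to the allyl ketone F6. Corey–Bakshi–Shibata reduction with (R)-2-methyl-CBS-oxazaborolidine and BH3·SMe2, in which the quaternary C4 is the large group and the allyl group the small one, should return 7 as the 3S alcohol.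

**Step 19.** The alkoxide formed from the free tertiary hydroxyl may undergo retro-aldol cleavage, or the α-silyloxy centre C11 may epimerise, before the ylide has reacted. Fallback, masking the hydroxyl: aldehyde 23 would be silylated with N-(trimethylsilyl)imidazole to the trimethylsilyl ether aldehyde F7, methylenated to the trimethylsilyl ether diene F8, and the trimethylsilyl group removed with K2CO3 in MeOH to give 24.

**Step 7.** Cleavage and oxidation of the neopentyl-type primary silyl ether in one flask may be incomplete, or the tertiary triethylsilyl ether may be lost on warming. Fallback, two separate operations: 8 would be treated with pyridinium p-toluenesulfonate in MeOH/CH2Cl2 at 0 °C to give the primary alcohol F9, which Dess–Martin periodinane would oxidise to 9.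

## Further compounds

F1 | step 22 | (3R,4R,5Z)-4-(tert-butyldimethylsilyloxy)-3-methylundeca-1,5,10-trien-3-ol | C=C[C@@](C)(O)[C@H](O[Si](C)(C)C(C)(C)C)/C=C\CCCC=C
F2 | step 22 | relay ester, C8 OTES | C=C[C@@](C)(OC(=O)C[C@H](C=C)C[C@H](O[Si](C)(C)C(C)(C)C)[C@@]1(C)CC[C@H](O1)[C@](C)(O[Si](CC)(CC)CC)C=C)[C@H](O[Si](C)(C)C(C)(C)C)/C=C\CCCC=C
F3 | step 22 | relay ester, C8 OH | C=C[C@@](C)(OC(=O)C[C@H](C=C)C[C@H](O[Si](C)(C)C(C)(C)C)[C@@]1(C)CC[C@H](O1)[C@](C)(O)C=C)[C@H](O[Si](C)(C)C(C)(C)C)/C=C\CCCC=C
F4 | step 20 | mixed anhydride of 15 with 2,4,6-trichlorobenzoic acid | O=C(OC(=O)c1c(Cl)cc(Cl)cc1Cl)C[C@H](C=C)C[C@H](O[Si](C)(C)C(C)(C)C)[C@@]1(C)CC[C@H](O1)[C@](C)(O[Si](CC)(CC)CC)C=C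
F5 | step 14 | 1-[(4R)-2,2-dimethyl-1,3-dioxolan-4-yl]prop-2-en-1-one | C=CC(=O)[C@H]1COC(C)(C)O1
F6 | step 5 | allyl ketone at C3 (4R,7S,8R) | C=CCC(=O)[C@@]1(C)CC[C@H](O1)[C@](C)(O[Si](CC)(CC)CC)CO[Si](CC)(CC)CC
F7 | step 19 | trimethylsilyl ether of aldehyde 23 | C=C[C@@](C)(O[Si](C)(C)C)[C@H](O[Si](C)(C)C(C)(C)C)C=O
F8 | step 19 | trimethylsilyl ether of diene alcohol 24 | C=C[C@@](C)(O[Si](C)(C)C)[C@H](O[Si](C)(C)C(C)(C)C)C=C
F9 | step 7 | primary alcohol at C9 (C3 OTBS, C8 OTES) | C=CC[C@H](O[Si](C)(C)C(C)(C)C)[C@@]1(C)CC[C@H](O1)[C@](C)(O[Si](CC)(CC)CC)CO
A1 | alternative 1 | oxabicyclic keto aldehyde | C1[C@@]2(C)C=C[C@H](O2)[C@H](C1=O)CC=O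
A2 | alternative 1 | 2-methylfuran | Cc1ccco1
A3 | alternative 1 | (E)-4-(trimethylsilyloxy)penta-2,4-dienal | C=C(O[Si](C)(C)C)/C=C/C=O
A4 | alternative 2 | α-methylene lactone with C3 ketone | C=C1C(=O)O[C@]2(C)CC[C@@H]1CC(=O)[C@@]1(C)CC[C@H](O1)[C@](C)(O[Si](CC)(CC)CC)CC[C@H]2OC(C)=O
A5 | alternative 2 | macrocyclic (E)-enone with acrylate on the C12 oxygen | C=CC(=O)O[C@]1(C)CC/C=C/C(=O)[C@@]2(C)CC[C@H](O2)[C@](C)(O[Si](CC)(CC)CC)CC[C@H]1OC(C)=O
A6 | alternative 3 | macrocyclic C11 ketone with saturated lactone | C1C(=O)O[C@]2(C)CC[C@@H]1C[C@H](O[Si](C)(C)C(C)(C)C)[C@@]1(C)CC[C@H](O1)[C@](C)(O[Si](CC)(CC)CC)CCC2=O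
A7 | alternative 3 | C8 N-(acyloxy)phthalimide ester with C11 vinyl ketone | C1C(=O)O[C@](C)(CC[C@@H]1C[C@H](O[Si](C)(C)C(C)(C)C)[C@@]2(C)CC[C@H](O2)[C@](C)(O[Si](CC)(CC)CC)C(=O)ON3C(=O)c4ccccc4C3=O)C(=O)C=C
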